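The O6–acyl bond of the vanillate is cut first. Next comes C6–C7 of the seven-membered ring (C1, C5, C6, C7, C8, C9, C10), then C8–C9, C1–C10 and C1–C5. This leads back to (S)-terpinen-4-ol, vinylmagnesium bromide, 2-bromoallyltrimethylsilane and vanillic acid.
Inside the cycloheptane ring, C6(O)–C7H2–C8(=C14H2) is a homoallylic alcohol whose double bond lies outside the ring. A C6 aldehyde and an allylsilane C7H2=C8–C14H2–Si give exactly this unit when C7 bonds to C6 and silicon leaves.
In the forward direction the cyclohexene of terpinen-4-ol is cleaved and re-closed to the cyclopentene C1–C5, and the C10–C9 arm is added at C1. A temporary δ-lactone tells the two arms apart, and the vinyllithium brings in C8, C7 and C14. The cycloheptane closes last, followed by acylation and desilylation.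
C4 comes from the chiral pool and C1 from vinyl addition anti to the C4 silyloxy group. C5 is set by equilibration of the aldehyde, C9 by a CBS reduction under reagent control, and C6 by the chair-like transition state of the ring closure.

Key step: step 13

Remark on numbering: C1 is the quaternary carbon bearing methyl C15, C2 and C3 are the cyclopentane CH2 groups, C4 is the isopropyl carbinol and C5 the ring-fusion CH. C6 is the acylated carbinol, C7 a CH2, C8 carries =C14H2, C9 is the free carbinol and C10 a CH2. β is the side of C15 and α the side of H5. The target is 1R,4R,5S,6S,9S, with O4 β and O6 and O9 α.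
Assumption: (S)-terpinen-4-ol is used as a single enantiomer, and its enantiomeric purity fixes that of the whole route.

Step 1
Reactants: 1 (S)-terpinen-4-ol
Product: 2 (S)-1-isopropyl-4-methyl-1-(triethylsilyloxy)cyclohex-3-ene
Conditions: TESOTf, 2,6-lutidine, CH2Cl2, 0 °C to rt
Reagents that add atoms: triethylsilyl trifluoromethanesulfonate, CC[Si](CC)(CC)OS(=O)(=O)C(F)(F)F
Why: Silylation with a silyl triflate and a hindered pyridine base is the standard way to cap a tertiary alcohol, it leaves the C4 stereocentre of the chiral pool untouched, and the silyl ether later blocks retro-aldol cleavage and shields the β face.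

Step 2
Reactants: 2 (S)-1-isopropyl-4-methyl-1-(triethylsilyloxy)cyclohex-3-ene
Product: 4 (S)-3-isopropyl-6-oxo-3-(triethylsilyloxy)heptanal, via secondary ozonide 3 (not isolated)
Conditions: O3, CH2Cl2, −78 °C; then PPh3, −78 °C to rt
Reagents that add atoms: ozone, [O-][O+]=O
Why: Ozonolysis with reductive work-up cleaves the only C=C bond into the methyl ketone (C1) and the aldehyde (C6) without touching the silyl ether or C4.

Step 3
Reactants: 4 (S)-3-isopropyl-6-oxo-3-(triethylsilyloxy)heptanal
Product: 5 (R)-5-isopropyl-2-methyl-5-(triethylsilyloxy)cyclopent-1-ene-1-carbaldehyde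
Conditions: piperidine (30 mol %), AcOH (30 mol %), 4 Å MS, toluene, 50 °C
Reagents that add atoms: none
Why: In this amine-catalysed intramolecular aldol condensation only the aldehyde forms an enamine, so C5 attacks the C1 ketone in a five-membered closure helped by the fully substituted C4 (a hydroxide base would instead give the acetylcyclopentene), and the acid-assisted dehydration should take the basic new C1 hydroxyl rather than the non-basic, shielded silyloxy group at C4.

Step 4
Reactants: 5 (R)-5-isopropyl-2-methyl-5-(triethylsilyloxy)cyclopent-1-ene-1-carbaldehyde; 6 vinylmagnesium bromide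
Product: 8 (1R,2R,5R)-5-isopropyl-2-methyl-5-(triethylsilyloxy)-2-vinylcyclopentane-1-carbaldehyde, via trimethylsilyl enol ether 7 (not isolated)
Conditions: 6 (2 equiv), CuBr·SMe2 (20 mol %), TMSCl, DMPU, THF, −78 °C; crude 7: K2CO3 (10 mol %), MeOH, 0 °C to rt
Reagents that add atoms: chlorotrimethylsilane, C[Si](C)(C)Cl (its silyl group is carried by 7 only)
Why: The TMSCl-accelerated copper-catalysed conjugate addition of a Grignard reagent builds quaternary carbons on β,β-disubstituted enals; the triethylsilyl group, turned away from the isopropyl group, lies over the β face so that vinyl should enter C1 from the α face, the enolate is caught as 7 before it can expel the silyloxy group, and carbonate-catalysed methanolysis equilibrates C5 to the aldehyde standing trans to isopropyl and vinyl (H5 α).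

Step 5
Reactants: 8 (1R,2R,5R)-5-isopropyl-2-methyl-5-(triethylsilyloxy)-2-vinylcyclopentane-1-carbaldehyde
Product: 10 2-[(1R,2S,3R)-2-(hydroxymethyl)-3-isopropyl-1-methyl-3-(triethylsilyloxy)cyclopentyl]ethanol, via bis(9-BBN) adduct 9 (not isolated)
Conditions: 9-BBN (3 equiv), THF, 0 °C to rt; then NaOH, H2O2, 0 °C
Reagents that add atoms: hydrogen peroxide, OO; 9-borabicyclo[3.3.1]nonane, B1C2CCCC1CCC2 (its boron is carried by 9 only)
Why: In this hydroboration–oxidation 9-BBN places boron on the terminal carbon C9 of the monosubstituted alkene and reduces the aldehyde in the same operation, and no stereocentre is formed or touched.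

Step 6
Reactants: 10 2-[(1R,2S,3R)-2-(hydroxymethyl)-3-isopropyl-1-methyl-3-(triethylsilyloxy)cyclopentyl]ethanol
Product: 12 (4aR,7R,7aS)-7-isopropyl-4a-methyl-7-(triethylsilyloxy)hexahydrocyclopenta[c]pyran-3(1H)-one, via lactol 11 (not isolated)
Conditions: TEMPO (20 mol %), PhI(OAc)2 (2.5 equiv), CH2Cl2, rt
Reagents that add atoms: none
Why: In this oxoammonium-mediated oxidative lactonisation of a 1,5-diol the bulky oxidant takes the unhindered C9 carbinol before the C6 carbinol that is flanked by two quaternary carbons, the aldehyde closes to lactol 11 and this is oxidised further, so the two arms are told apart without protecting groups.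

Step 7
Reactants: 12 (4aR,7R,7aS)-7-isopropyl-4a-methyl-7-(triethylsilyloxy)hexahydrocyclopenta[c]pyran-3(1H)-one; 13 2-bromoallyltrimethylsilane
Product: 15 1-[(1R,2S,3R)-2-(hydroxymethyl)-3-isopropyl-1-methyl-3-(triethylsilyloxy)cyclopentyl]-3-[(trimethylsilyl)methyl]but-3-en-2-one, via vinyllithium 14 (not isolated)
Conditions: 13, t-BuLi (2 equiv per 13), Et2O, −78 °C; then 12, THF, −78 °C; AcOH quench at −78 °C
Reagents that add atoms: tert-butyllithium, [Li]C(C)(C)C (its lithium is carried by 14 only)
Why: Bromine–lithium exchange followed by single addition of the vinyllithium to a δ-lactone, whose tetrahedral lithium alkoxide persists at −78 °C until the acidic quench, forms C8–C9 at the ketone level and frees O6 in the same step.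

Step 8
Reactants: 15 1-[(1R,2S,3R)-2-(hydroxymethyl)-3-isopropyl-1-methyl-3-(triethylsilyloxy)cyclopentyl]-3-[(trimethylsilyl)methyl]but-3-en-2-one
Product: 16 [(1S,2R,5R)-5-isopropyl-2-methyl-2-{2-oxo-3-[(trimethylsilyl)methyl]but-3-enyl}-5-(triethylsilyloxy)cyclopentyl]methyl acetate
Conditions: Ac2O, pyridine, DMAP (5 mol %), CH2Cl2, 0 °C to rt
Reagents that add atoms: acetic anhydride, CC(=O)OC(C)=O
Why: DMAP-catalysed acetylation of the primary alcohol drains any hemiketal form into the open enone and masks O6 with a group that is orthogonal to every silyl ether of the route.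

Step 9
Reactants: 16 [(1S,2R,5R)-5-isopropyl-2-methyl-2-{2-oxo-3-[(trimethylsilyl)methyl]but-3-enyl}-5-(triethylsilyloxy)cyclopentyl]methyl acetate
Product: 17 [(1S,2R,5R)-2-{(2S)-2-hydroxy-3-[(trimethylsilyl)methyl]but-3-enyl}-5-isopropyl-2-methyl-5-(triethylsilyloxy)cyclopentyl]methyl acetate
Conditions: (R)-2-methyl-CBS-oxazaborolidine (30 mol %), catecholborane, toluene, −78 °C
Reagents that add atoms: none
Why: In the Corey–Bakshi–Shibata reduction the α-branched alkenyl group acts as the large and the C10 methylene as the small ketone substituent, so the (R)-catalyst should deliver hydride to give the 9S alcohol under reagent control, while catecholborane at low temperature neither hydroborates the allylsilane nor reduces the acetate.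

Step 10
Reactants: 17 [(1S,2R,5R)-2-{(2S)-2-hydroxy-3-[(trimethylsilyl)methyl]but-3-enyl}-5-isopropyl-2-methyl-5-(triethylsilyloxy)cyclopentyl]methyl acetate
Product: 18 [(1S,2R,5R)-2-{(2S)-2-(tert-butyldimethylsilyloxy)-3-[(trimethylsilyl)methyl]but-3-enyl}-5-isopropyl-2-methyl-5-(triethylsilyloxy)cyclopentyl]methyl acetate
Conditions: TBSCl, imidazole, DMF, rt
Reagents that add atoms: tert-butyldimethylsilyl chloride, CC(C)(C)[Si](C)(C)Cl
Why: Routine silylation of a secondary allylic alcohol under weakly basic conditions leaves the allylsilane and C9 untouched and installs a group that withstands BF3 at low temperature.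

Step 11
Reactants: 18 [(1S,2R,5R)-2-{(2S)-2-(tert-butyldimethylsilyloxy)-3-[(trimethylsilyl)methyl]but-3-enyl}-5-isopropyl-2-methyl-5-(triethylsilyloxy)cyclopentyl]methyl acetate
Product: 19 [(1S,2R,5R)-2-{(2S)-2-(tert-butyldimethylsilyloxy)-3-[(trimethylsilyl)methyl]but-3-enyl}-5-isopropyl-2-methyl-5-(triethylsilyloxy)cyclopentyl]methanol
Conditions: K2CO3 (20 mol %), MeOH, rt
Reagents that add atoms: none
Why: Base-catalysed transesterification removes only the acetate, since the alkyl silyl ethers and the allylsilane are inert to carbonate in methanol.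

Step 12
Reactants: 19 [(1S,2R,5R)-2-{(2S)-2-(tert-butyldimethylsilyloxy)-3-[(trimethylsilyl)methyl]but-3-enyl}-5-isopropyl-2-methyl-5-(triethylsilyloxy)cyclopentyl]methanol
Product: 20 (1R,2R,5R)-2-{(2S)-2-(tert-butyldimethylsilyloxy)-3-[(trimethylsilyl)methyl]but-3-enyl}-5-isopropyl-2-methyl-5-(triethylsilyloxy)cyclopentane-1-carbaldehyde
Conditions: Dess–Martin periodinane, pyridine, CH2Cl2, 0 °C to rt
Reagents that add atoms: none
Why: The pyridine-buffered Dess–Martin oxidation reaches the hindered aldehyde without strong acid or base, so the allylsilane, the C5 configuration and the β-silyloxy group are kept.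

Step 13
Reactants: 20 (1R,2R,5R)-2-{(2S)-2-(tert-butyldimethylsilyloxy)-3-[(trimethylsilyl)methyl]but-3-enyl}-5-isopropyl-2-methyl-5-(triethylsilyloxy)cyclopentane-1-carbaldehyde
Product: 21 (1R,4R,5S,6S,9S)-9-(tert-butyldimethylsilyloxy)-4-(triethylsilyloxy)dauc-8(14)-en-6-ol
Conditions: BF3·OEt2 (1.5 equiv), 2,6-di-tert-butyl-4-methylpyridine, CH2Cl2 (0.005 M), −78 °C; aq NaHCO3
Reagents that add atoms: none
Why: BF3 binds the oxygen of the C6 aldehyde, the unsubstituted terminus C7 of the allylsilane attacks C6 while the C14–Si bond lies parallel to the π system and stabilises the charge growing at C8, and fluoride-assisted loss of Me3Si then leaves C8=C14 as an exocyclic methylene group. The closest known reaction type is the intramolecular Hosomi–Sakurai allylation of ω-formyl 2-substituted allylsilanes, which gives 3-methylenecycloalkanols in the five-, six- and seven-membered series. The cycloheptane closes 7-exo-trig at the carbonyl group and endo with respect to the allylsilane π bond, since C7 and C8 both become ring atoms. The new stereocentre C6 is controlled by the trans-fused chair-like transition state that the two trans arms on the cyclopentane impose: the BF3-bound oxygen takes the equatorial α position, because the axial β position would press it against the axial C15 methyl group and the C4 silyloxy group, and this gives 6S with H6 anti to H5. C–C bond formation must win over protodesilylation, the carbonyl-ene path and ionisation of the silyl ethers; the more nucleophilic 2-alkyl-substituted allylsilane, the preorganisation by quaternary C1 and the ring, the hindered pyridine as proton trap, high dilution and −78 °C should secure this, and ionisation at C9 gains no help from silicon because the resulting allyl cation would not be β to it. Because O4 and O9 stay silylated, 21 offers a single acylation site.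

Step 14
Reactants: 22 vanillic acid
Product: 24 4-(tert-butyldimethylsilyloxy)-3-methoxybenzoic acid, via bis-silylated vanillic acid 23 (not isolated)
Conditions: TBSCl (2.5 equiv), imidazole, DMF, rt; then AcOH–THF–H2O, rt
Reagents that add atoms: tert-butyldimethylsilyl chloride, CC(C)(C)[Si](C)(C)Cl
Why: Exhaustive silylation followed by hydrolysis of the far more labile silyl ester is the routine way to a phenol-protected hydroxybenzoic acid, and the aryl silyl ether falls in the final fluoride step together with the others.

Step 15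
Reactants: 21 (1R,4R,5S,6S,9S)-9-(tert-butyldimethylsilyloxy)-4-(triethylsilyloxy)dauc-8(14)-en-6-ol; 24 4-(tert-butyldimethylsilyloxy)-3-methoxybenzoic acid
Product: 25 (1R,4R,5S,6S,9S)-9-(tert-butyldimethylsilyloxy)-4-(triethylsilyloxy)dauc-8(14)-en-6-yl 4-(tert-butyldimethylsilyloxy)-3-methoxybenzoate
Conditions: DCC, DMAP, CH2Cl2, rt to 40 °C
Reagents that add atoms: none
Why: The Steglich esterification meets only one free hydroxyl, the equatorial O6 on the open α face, and keeps the C6 configuration because the C6–O bond is not broken.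

Step 16
Reactants: 25 (1R,4R,5S,6S,9S)-9-(tert-butyldimethylsilyloxy)-4-(triethylsilyloxy)dauc-8(14)-en-6-yl 4-(tert-butyldimethylsilyloxy)-3-methoxybenzoate
Product: 26 (1R,4R,5S,6S,9S)-4,9-dihydroxydauc-8(14)-en-6-yl 4-hydroxy-3-methoxybenzoate (CNP0330487.1)
Conditions: HF·pyridine, pyridine, THF, 0 °C to rt
Reagents that add atoms: none
Why: Fluoride-driven cleavage with buffered HF·pyridine removes the tertiary, the allylic and the aryl silyl ether in one operation and is mild enough for the benzoate ester, the allylic alcohol and the exocyclic alkene, with no stereocentre affected.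

Compound list
1 | (S)-terpinen-4-ol, (1S)-1-isopropyl-4-methylcyclohex-3-en-1-ol | C1C=C(C)CC[C@@]1(O)C(C)C | starting material
2 | (S)-1-isopropyl-4-methyl-1-(triethylsilyloxy)cyclohex-3-ene | C1C=C(C)CC[C@@]1(O[Si](CC)(CC)CC)C(C)C | intermediate
3 | secondary ozonide of 2 (1,2,4-trioxolane across the former C=C, both bridgehead diastereomers, not isolated) | CC12CC[C@@](O[Si](CC)(CC)CC)(C(C)C)CC(OO1)O2 | intermediate
4 | (S)-3-isopropyl-6-oxo-3-(triethylsilyloxy)heptanal | CC(=O)CC[C@@](CC=O)(O[Si](CC)(CC)CC)C(C)C | intermediate
5 | (R)-5-isopropyl-2-methyl-5-(triethylsilyloxy)cyclopent-1-ene-1-carbaldehyde | O=CC1=C(C)CC[C@@]1(O[Si](CC)(CC)CC)C(C)C | intermediate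
6 | vinylmagnesium bromide | C=C[Mg]Br | starting material
7 | trimethylsilyl enol ether of 8 (C5=C6H–OTMS, geometry of no consequence; 1R,4R; not isolated) | C[Si](C)(C)OC=C1[C@](C)(CC[C@@]1(O[Si](CC)(CC)CC)C(C)C)C=C | intermediate
8 | (1R,2R,5R)-5-isopropyl-2-methyl-5-(triethylsilyloxy)-2-vinylcyclopentane-1-carbaldehyde (CHO, methyl and OTES β; vinyl, isopropyl and H5 α) | O=C[C@@H]1[C@](C)(CC[C@@]1(O[Si](CC)(CC)CC)C(C)C)C=C | intermediate
9 | bis(9-BBN) adduct: O6-boryl ether and C9-borane of 10 (not isolated) | C(OB2C3CCCC2CCC3)[C@@H]1[C@](C)(CC[C@@]1(O[Si](CC)(CC)CC)C(C)C)CCB2C3CCCC2CCC3 | intermediate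
10 | 2-[(1R,2S,3R)-2-(hydroxymethyl)-3-isopropyl-1-methyl-3-(triethylsilyloxy)cyclopentyl]ethanol | OC[C@@H]1[C@](C)(CC[C@@]1(O[Si](CC)(CC)CC)C(C)C)CCO | intermediate
11 | lactol of 12, (4aR,7R,7aS)-7-isopropyl-4a-methyl-7-(triethylsilyloxy)octahydrocyclopenta[c]pyran-3-ol (both anomers, not isolated) | OC1C[C@@]2(C)CC[C@@](O[Si](CC)(CC)CC)(C(C)C)[C@@H]2CO1 | intermediate
12 | (4aR,7R,7aS)-7-isopropyl-4a-methyl-7-(triethylsilyloxy)hexahydrocyclopenta[c]pyran-3(1H)-one (trans-fused δ-lactone, C9 carbonyl, O6 ring oxygen) | O=C1C[C@@]2(C)CC[C@@](O[Si](CC)(CC)CC)(C(C)C)[C@@H]2CO1 | intermediate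
13 | 2-bromoallyltrimethylsilane | C=C(Br)C[Si](C)(C)C | starting material
14 | [3-(trimethylsilyl)prop-1-en-2-yl]lithium (not isolated) | [Li]C(=C)C[Si](C)(C)C | intermediate
15 | 1-[(1R,2S,3R)-2-(hydroxymethyl)-3-isopropyl-1-methyl-3-(triethylsilyloxy)cyclopentyl]-3-[(trimethylsilyl)methyl]but-3-en-2-one | OC[C@@H]1[C@](C)(CC[C@@]1(O[Si](CC)(CC)CC)C(C)C)CC(=O)C(=C)C[Si](C)(C)C | intermediate
16 | O6-acetate of 15 | CC(=O)OC[C@@H]1[C@](C)(CC[C@@]1(O[Si](CC)(CC)CC)C(C)C)CC(=O)C(=C)C[Si](C)(C)C | intermediate
17 | (9S)-allylic alcohol, O6-acetate | CC(=O)OC[C@@H]1[C@](C)(CC[C@@]1(O[Si](CC)(CC)CC)C(C)C)C[C@@H](C(=C)C[Si](C)(C)C)O | intermediate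
18 | O9-TBS ether of 17 | CC(=O)OC[C@@H]1[C@](C)(CC[C@@]1(O[Si](CC)(CC)CC)C(C)C)C[C@@H](C(=C)C[Si](C)(C)C)O[Si](C)(C)C(C)(C)C | intermediate
19 | primary alcohol (free O6, O4-TES, O9-TBS, allylsilane) | OC[C@@H]1[C@](C)(CC[C@@]1(O[Si](CC)(CC)CC)C(C)C)C[C@@H](C(=C)C[Si](C)(C)C)O[Si](C)(C)C(C)(C)C | intermediate
20 | (1R,2R,5R)-2-{(2S)-2-(tert-butyldimethylsilyloxy)-3-[(trimethylsilyl)methyl]but-3-enyl}-5-isopropyl-2-methyl-5-(triethylsilyloxy)cyclopentane-1-carbaldehyde (precursor of the key step) | O=C[C@@H]1[C@](C)(CC[C@@]1(O[Si](CC)(CC)CC)C(C)C)C[C@@H](C(=C)C[Si](C)(C)C)O[Si](C)(C)C(C)(C)C | intermediate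
21 | (1R,4R,5S,6S,9S)-9-(tert-butyldimethylsilyloxy)-4-(triethylsilyloxy)dauc-8(14)-en-6-ol (product of the key step) | C=C1C[C@H](O)[C@@H]2[C@](C)(CC[C@@]2(O[Si](CC)(CC)CC)C(C)C)C[C@@H]1O[Si](C)(C)C(C)(C)C | intermediate
22 | vanillic acid | COc1cc(C(=O)O)ccc1O | starting material
23 | tert-butyldimethylsilyl 4-(tert-butyldimethylsilyloxy)-3-methoxybenzoate (not isolated) | COc1cc(C(=O)O[Si](C)(C)C(C)(C)C)ccc1O[Si](C)(C)C(C)(C)C | intermediate
24 | 4-(tert-butyldimethylsilyloxy)-3-methoxybenzoic acid | COc1cc(C(=O)O)ccc1O[Si](C)(C)C(C)(C)C | intermediate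
25 | fully silylated ester, 6-O-[4-(TBSO)-3-methoxybenzoate] of 21 | C=C1C[C@H](OC(=O)c2ccc(O[Si](C)(C)C(C)(C)C)c(OC)c2)[C@@H]2[C@](C)(CC[C@@]2(O[Si](CC)(CC)CC)C(C)C)C[C@@H]1O[Si](C)(C)C(C)(C)C | intermediate
26 | (1R,4R,5S,6S,9S)-4,9-dihydroxydauc-8(14)-en-6-yl 4-hydroxy-3-methoxybenzoate (CNP0330487.1) | C=C1C[C@H](OC(=O)c2ccc(O)c(OC)c2)[C@@H]2[C@](C)(CC[C@@]2(O)C(C)C)C[C@@H]1O | target

Total step count: 16. Longest linear sequence: 15 (steps 1–13, 15 and 16, from 1).

Steps most likely to fail

Step 4. Direct 1,2-addition may compete with the hindered 1,4-addition. The facial selectivity at C1 may be incomplete. The silyloxy group may also be lost by β-elimination while C5 is equilibrated. The fallback sets out from 5 and comes back at 15, and it replaces organocopper chemistry by a sigmatropic rearrangement that forms no enolate. Reduction of 5 with i-Bu2AlH gives the allylic alcohol F1. Heating F1 with N,N-dimethylacetamide dimethyl acetal in toluene (Eschenmoser–Claisen rearrangement) carries the two-carbon unit from O6 to C1. This should occur on the face turned away from the silyloxy group that neighbours the migrating terminus, and it gives the unsaturated amide F2 with an exocyclic C5=C6 methylene group. Hydroboration of F2 with 9-BBN on the same face and oxidation give the hydroxy amide F3. Two equivalents of vinyllithium 14 then convert the amide of F3 into the hydroxy enone 15.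

Step 3. The silyloxy group may be lost from enamine or dienamine intermediates during the warm amine-catalysed dehydration. The fallback sets out from 4 and comes back at 5, and it separates bond formation from dehydration so that the leaving group is chosen chemically. L-Proline in DMSO at rt should stop at the aldol F4. Trifluoroacetic anhydride and Et3N acylate only the new tertiary C1 hydroxyl to give the trifluoroacetate F5. DBU at 0 °C then expels trifluoroacetate, a far better leaving group than the silyloxide, to give 5.

Step 13. A slow seven-membered closure may let protodesilylation, a carbonyl-ene path or Lewis-acid attack on the tertiary silyl ether compete, and the facial selectivity at the aldehyde may be incomplete. The fallback sets out from 20 and comes back at 21. It forms the same C6–C7 bond with a neutral organochromium reagent in place of Lewis-acid activation. Bromodesilylation of 20 with NBS in CH2Cl2 at −78 °C gives the allylic bromide F6. Slow addition of F6 to CrCl2 in THF under high dilution (intramolecular Nozaki–Hiyama allylation) should give 21 through a closed transition state. Both allyl termini are CH2 groups, so the constitution is unchanged.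

Further compounds
F1 | step 4 | (R)-[5-isopropyl-2-methyl-5-(triethylsilyloxy)cyclopent-1-en-1-yl]methanol | OCC1=C(C)CC[C@@]1(O[Si](CC)(CC)CC)C(C)C
F2 | step 4 | 2-[(1R,3R)-3-isopropyl-1-methyl-2-methylidene-3-(triethylsilyloxy)cyclopentyl]-N,N-dimethylacetamide | C=C1[C@](C)(CC[C@@]1(O[Si](CC)(CC)CC)C(C)C)CC(=O)N(C)C
F3 | step 4 | 2-[(1R,2S,3R)-2-(hydroxymethyl)-3-isopropyl-1-methyl-3-(triethylsilyloxy)cyclopentyl]-N,N-dimethylacetamide | OC[C@@H]1[C@](C)(CC[C@@]1(O[Si](CC)(CC)CC)C(C)C)CC(=O)N(C)C
F4 | step 3 | (5R)-2-hydroxy-5-isopropyl-2-methyl-5-(triethylsilyloxy)cyclopentane-1-carbaldehyde (configuration at the two new centres of no consequence) | O=CC1C(C)(O)CC[C@@]1(O[Si](CC)(CC)CC)C(C)C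
F5 | step 3 | trifluoroacetate of F4 at the new tertiary hydroxyl | O=CC1C(C)(OC(=O)C(F)(F)F)CC[C@@]1(O[Si](CC)(CC)CC)C(C)C
F6 | step 13 | (1R,2R,5R)-2-[(2S)-3-(bromomethyl)-2-(tert-butyldimethylsilyloxy)but-3-enyl]-5-isopropyl-2-methyl-5-(triethylsilyloxy)cyclopentane-1-carbaldehyde | O=C[C@@H]1[C@](C)(CC[C@@]1(O[Si](CC)(CC)CC)C(C)C)C[C@@H](C(=C)CBr)O[Si](C)(C)C(C)(C)C
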